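Q, the product of G, reads 17.5% of the G and D charged by 4.00 min in the elm flask and 17.9% at 20.0 min, so it stands still within the scatter of 0.5 percentage points.

| setting | elm | birch | flask |
|---|---|---|---|
| G | 5 mM | 5 mM | 5.0 mM |
| D | 5 mM | 5 mM | 5.0 mM |
| E | 12.5 mM | 12.5 mM | 12.5 mM |
| temperature | 25 °C | 10 °C | 25 °C |
| remark | the very flask that is asked about, followed so far | run made earlier |  |
| time |  |  | 20 min |

| run | time / min | Q / % |
|---|---|---|
| elm | 1.33 | 16.8 |
| elm | 4.00 | 17.5 |
| elm | 8.00 | 17.7 |
| elm | 10.0 | 17.5 |
| elm | 15.0 | 18.3 |
| elm | 20.0 | 17.9 |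
| birch | 3.00 | 19.9 |
| birch | 8.00 | 20.7 |
| birch | 15.0 | 21.6 |
| birch | 20.0 | 21.1 |
| birch | 30.0 | 22.1 |
| birch | 40.0 | 22.0 |

(readings scatter by 0.5 percentage points)

- E is single-handed; G and D are mirror images of each other, charged as a racemate, each of them at the stated concentration
- Q taken out counts as made
- the earlier runs were read with a standard deviation of 0.5 percentage points
- what may be going on: E + G -> Q; E + D -> L; G <-> D; E <-> J; E -> Z
- additions bring no volume worth counting
- the handed part of E does not stay in what it makes, so the products of the two hands are mirror images too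

- summer: at 20 min raise the temperature by 20 K, then wait 10 min
- noon: at 20 min add E, 50.0% of the amount charged, then wait 10 min
- spring: change nothing and wait 10 min more
- autumn: at 20 min take out 90% of the Q then present, then wait 10 min

- Q, in percent of the G and D together first charged, at 20 min
- the option that brings most further Q ("none" if no option brings more than 2 percentage points) (summer / noon / spring / autumn / none)
- Q present, with what was taken out counted in, in percent of the G and D together first charged, after noon
- Q present, with what was taken out counted in, in percent of the G and D together first charged, after autumn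

That looks wrong to me. The elm flask is charged with 12.5 mM of E, more than the 10.0 mM of G and D together, and if each Q cost one G, 3.21 mM of the 5.0 mM of G is still there, yet Q stops.

A reagent that fades while it works clears this up. I take G to be lost at a rate k times E, a pseudo-first-order loss whose rate constant fades, and E to decay on its own with a time constant τ. Integrating the exponential gives ln(G charged / G left) = k × E charged × τ, so the loss has a ceiling that grows with the E charged. I carry the reach per mM of E, the logarithm of G charged over G left, divided by E charged: 0.0355 mM⁻¹. The colder birch flask, charged alike, reads higher, 22.0% at 40.0 min, so the same charge reaches further there.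

On this rule, waiting, warming and taking out Q add no E, so they bring nothing. Noon adds 6.25 mM, which on this rule takes G down to 2.57 mM and Q to 24.3%.

The forecast gives 17.9% now, noon as best, 24.5% after noon and 18% after autumn, holding that “the reaction has stopped because E has died, not because G ran out”. My noon figure lies a little below its own.

The flask gives 18.0%; noon brings 7.5 points more, to 25.5%, and autumn ends at 18.0%.

    E + G → Q (k = 2.00 M⁻¹ s⁻¹, Ea = 56.0 kJ mol⁻¹)
    E + D → L (k = 0.800 M⁻¹ s⁻¹, Ea = 40.0 kJ mol⁻¹)
    G ⇌ D (k = 0.980 s⁻¹, Ea = 71.0 kJ mol⁻¹)
    E ⇌ J (K = 0.550, k = 0.00750 s⁻¹, Ea = 77.0 kJ mol⁻¹, ΔH = −32.0 kJ mol⁻¹)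
    E → Z (k = 0.0480 s⁻¹, Ea = 74.0 kJ mol⁻¹)
    (constants at 25 °C)

In the elm flask E falls to 0.819% of its charge by 2.00 min, with Z at 9.57 mM and Q at 17.4%, and Q then holds 18.0% as late as 200 min. G and D stay equal meanwhile, each at 37.4% at 20.0 min, with L at 7.23%, so G is 3.74 mM, more than my 3.21 mM. With that G, the reach drops from 0.0355 mM⁻¹ to 0.0233 mM⁻¹. For the neighbour flask charged with 31 mM of E, this reach gives G at 24.3%, and that flask holds 23.6%.

The runs come from a simulation on assumed constants; the scatter is artificial.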